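A direct plan would condense acetophenone A1 (ring A with its acetyl group and free 6'-hydroxyl) with aldehyde A2 (ring B with the finished side chain) to chalcone A3 and would close ring C by Algar–Flynn–Oyamada oxidation.
Its weakest step would be that oxidative cyclisation: the 6'-methoxy group of A3, beside the carbonyl, would be expected to divert it largely to the aurone.
Second would be the persulfate hydroxylation that would add the C6 oxygen of ring A on the way to A1: it would typically stall at low conversion.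
Third would be the enantioselective hydro-oxygenation of the 1,1-disubstituted alkene A4 that would set the stereocentre of A2: its C–O forming event would lack precedent.

The route disconnects ring C at O1–C8a and C4–C4a, so that ring A enters as a benzyne. The feature exploited is the pair of neighbouring substituents on C8a (O1) and C4a (the C4 carbonyl) next to the C5 methoxy group. That group steers the carboxylate oxygen of an arylpropiolic acid to the remote aryne carbon, the aryl anion takes over the acyl group, and the phenolate closes the pyranone onto the alkyne, three bonds in one operation. Ring A oxygens come from a symmetric hydroquinone, the 3-hydroxyl from C3 metalation and the stereocentre from the chiral pool, so persulfate oxidation, chalcone oxidation and untested asymmetric catalysis all disappear.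

Key step: step 10

Assumption: the symmetric 2,3-dimethoxyhydroquinone of step 1 and the (R)-hydroxy ester of step 4 are taken as catalogue compounds.

Step 1
Reactants: 1 2,3-dimethoxybenzene-1,4-diol
Product: 2 4-(benzyloxy)-2,3-dimethoxyphenol
Conditions: 1 (2 equiv), BnBr (1 equiv), K2CO3 (1 equiv), DMF, rt, N2; unreacted 1 recovered
Reagents that add atoms: benzyl bromide, BrCc1ccccc1
Why: Williamson etherification of a symmetric hydroquinone whose two hydroxyls are equivalent, so mono-benzylation with the diol in excess needs no regiocontrol.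

Step 2
Reactants: 2 4-(benzyloxy)-2,3-dimethoxyphenol
Product: 3 4-(benzyloxy)-6-bromo-2,3-dimethoxyphenol
Conditions: NBS (1.0 equiv), i-Pr2NH (10 mol %), CH2Cl2, −78 → 0 °C
Reagents that add atoms: N-bromosuccinimide, O=C1CCC(=O)N1Br
Why: Amine-catalysed ortho-selective electrophilic bromination of a phenol; C6 is the only free position ortho to the hydroxyl (the para position carries the benzyloxy group) and the free phenol outranks the ethers as director.

Step 3
Reactants: 3 4-(benzyloxy)-6-bromo-2,3-dimethoxyphenol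
Product: 6 4-(benzyloxy)-2,3-dimethoxy-6-(trimethylsilyl)phenyl trifluoromethanesulfonate, via aryl trimethylsilyl ether 4 (not isolated), via lithium 2-silylphenolate 5 (not isolated)
Conditions: HN(SiMe3)2, THF, 65 °C, then evaporation; n-BuLi (1.1 equiv), THF, −100 °C; Tf2O (1.2 equiv), −100 °C → rt
Reagents that add atoms: hexamethyldisilazane, C[Si](C)(C)N[Si](C)(C)C; trifluoromethanesulfonic anhydride, O=S(=O)(OS(=O)(=O)C(F)(F)F)C(F)(F)F
Why: Standard 2-silylaryl triflate synthesis from a 2-bromophenol: O-silylation, bromine–lithium exchange and 1,3 O→C silyl shift (retro-Brook rearrangement) give the lithium 2-silylphenolate, which triflic anhydride traps at oxygen.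

Step 4
Reactants: 7 methyl (2R)-3-hydroxy-2-methylpropanoate
Product: 8 methyl (2R)-3-(benzyloxy)-2-methylpropanoate
Conditions: BnOC(=NH)CCl3 (1.3 equiv), TfOH (5 mol %), CH2Cl2–cyclohexane, 0 °C → rt
Reagents that add atoms: benzyl 2,2,2-trichloroacetimidate, N=C(OCc1ccccc1)C(Cl)(Cl)Cl
Why: Acid-catalysed benzylation with the trichloroacetimidate avoids the base that would epimerise or β-eliminate the hydroxy ester, so the chiral-pool (R) centre is carried over unchanged.

Step 5
Reactants: 8 methyl (2R)-3-(benzyloxy)-2-methylpropanoate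
Product: 9 (2R)-3-(benzyloxy)-2-methylpropanal
Conditions: i-Bu2AlH (1.05 equiv), CH2Cl2, −78 °C; MeOH, then aq. potassium sodium tartrate; used at once without chromatography
Reagents that add atoms: none
Why: Partial ester reduction that stops at the tetrahedral aluminium hemiacetal at −78 °C and releases the aldehyde only on work-up; the α-centre should be retained if the aldehyde is not stored or chromatographed.

Step 6
Reactants: 9 (2R)-3-(benzyloxy)-2-methylpropanal
Product: 10 ({[(2S)-2-methylbut-3-en-1-yl]oxy}methyl)benzene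
Conditions: Ph3PCH3Br (1.5 equiv), KN(SiMe3)2 (1.4 equiv), THF, 0 °C; then 9, −78 → 0 °C
Reagents that add atoms: methyltriphenylphosphonium bromide, C[P+](c1ccccc1)(c1ccccc1)c1ccccc1.[Br-]
Why: Wittig methylenation with the lithium-free non-stabilised ylide at low temperature should outrun enolisation of the α-branched aldehyde; the centre is unchanged in space and becomes (S) only through the change in CIP priorities.

Step 7
Reactants: 10 ({[(2S)-2-methylbut-3-en-1-yl]oxy}methyl)benzene; 11 4-(benzyloxy)-3-bromobenzaldehyde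
Product: 13 4-(benzyloxy)-3-[(3S)-4-(benzyloxy)-3-methylbutyl]benzaldehyde, via B-alkyl-9-BBN adduct 12 (not isolated)
Conditions: 10 (1.3 equiv), 9-BBN-H (1.25 equiv), THF, 0 °C → rt; then 3 M aq K3PO4 (3 equiv), 11 (1.0 equiv), PdCl2(dppf) (5 mol %), DMF, 60 °C
Reagents that add atoms: none
Why: Anti-Markovnikov hydroboration of the terminal alkene followed by B-alkyl Suzuki–Miyaura coupling (oxidative addition of the aryl bromide to zerovalent palladium, base-assisted transfer of the primary alkyl group, reductive elimination); the alkene is in excess and the aqueous base is added before the aldehyde so that no B–H remains, and the stereocentre, β to boron, is not involved.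

Step 8
Reactants: 13 4-(benzyloxy)-3-[(3S)-4-(benzyloxy)-3-methylbutyl]benzaldehyde
Product: 14 1-(benzyloxy)-2-[(3S)-4-(benzyloxy)-3-methylbutyl]-4-(2,2-dibromoethenyl)benzene
Conditions: CBr4 (2 equiv), PPh3 (4 equiv), CH2Cl2, 0 °C
Reagents that add atoms: carbon tetrabromide, BrC(Br)(Br)Br
Why: First stage of the Corey–Fuchs sequence, a Wittig reaction of the aromatic aldehyde with the ylide Ph3P=CBr2 formed in the flask.

Step 9
Reactants: 14 1-(benzyloxy)-2-[(3S)-4-(benzyloxy)-3-methylbutyl]-4-(2,2-dibromoethenyl)benzene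
Product: 16 3-{4-(benzyloxy)-3-[(3S)-4-(benzyloxy)-3-methylbutyl]phenyl}prop-2-ynoic acid, via lithium arylacetylide 15 (not isolated)
Conditions: n-BuLi (2.2 equiv), THF, −78 °C, 1 h; CO2 (g), −78 → 0 °C; cold 1 M HCl
Reagents that add atoms: carbon dioxide, O=C=O
Why: Second stage of the Corey–Fuchs sequence: bromine–lithium exchange, Fritsch–Buttenberg–Wiechell 1,2-shift and deprotonation give the lithium acetylide, which CO2 carboxylates to the arylpropiolic acid.

Step 10
Reactants: 6 4-(benzyloxy)-2,3-dimethoxy-6-(trimethylsilyl)phenyl trifluoromethanesulfonate; 16 3-{4-(benzyloxy)-3-[(3S)-4-(benzyloxy)-3-methylbutyl]phenyl}prop-2-ynoic acid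
Product: 19 7-(benzyloxy)-2-{4-(benzyloxy)-3-[(3S)-4-(benzyloxy)-3-methylbutyl]phenyl}-5,6-dimethoxy-4H-chromen-4-one, via aryne 17 (not isolated), via 2-hydroxyaryl ynone 18 (not isolated)
Conditions: 6 (1.5 equiv), 16 (1.0 equiv), CsF (4 equiv), THF, 125 °C, sealed tube, 24 h
Reagents that add atoms: none
Why: Fluoride removes the silyl group of 6 and triflate leaves to give aryne 17; the caesium carboxylate of 16 adds through oxygen to the aryne carbon remote from the methoxy group (future C8a, O1–C8a bond), because a 3-alkoxyaryne is attacked at the terminus that places the developing aryl anion beside the inductively withdrawing OMe (future C4a), which is also the less hindered approach. The aryl anion then attacks the ester carbonyl through a benzoxetene-type alkoxide that collapses to the 2-acylphenolate of 18 (C4–C4a bond, net insertion of the aryne into the acyl C–O bond), and at 125 °C this acyl shift should outrun protonation to the simple aryl ester. The phenolate closes ring C by 6-endo-dig oxa-Michael addition to the ynone (O1–C2 bond), the mode favoured over 5-exo-dig closure to the aurone in aprotic medium, and the C3 carbanion takes up the proton that the acid delivered. The closest known reaction type is the intermolecular C–O addition of carboxylic acids to arynes, which gives 2-hydroxyaryl ketones and, from unsaturated acids, chromanones and flavones, together with the aryne route from salicylates to xanthones. No stereocentre is formed, and the remote (S) centre sits in a saturated chain without acidic hydrogens and is not touched. The selectivity needed is the orientation of the aryne insertion, which the C5 methoxy group secures, and the benzyl ethers leave no O–H to compete with the carboxylate.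

Step 11
Reactants: 19 7-(benzyloxy)-2-{4-(benzyloxy)-3-[(3S)-4-(benzyloxy)-3-methylbutyl]phenyl}-5,6-dimethoxy-4H-chromen-4-one
Product: 22 7-(benzyloxy)-2-{4-(benzyloxy)-3-[(3S)-4-(benzyloxy)-3-methylbutyl]phenyl}-3-hydroxy-5,6-dimethoxy-4H-chromen-4-one, via 3-lithioflavone 20 (not isolated), via flavon-3-yl dimethyl boronate 21 (not isolated)
Conditions: LiN(iPr)2 (1.5 equiv), THF, −78 °C, 30 min; B(OMe)3 (3 equiv), −78 → 0 °C; AcOH (2 equiv), 30% H2O2 (5 equiv), 0 °C → rt
Reagents that add atoms: hydrogen peroxide, OO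
Why: Lithiation of the flavone at C3 (the only vinylic C–H, acidified by the adjacent carbonyl), borylation with trimethyl borate and peroxide oxidation of the C–B bond under buffered conditions, the established way from 5-alkoxyflavones to flavonols.

Step 12
Reactants: 22 7-(benzyloxy)-2-{4-(benzyloxy)-3-[(3S)-4-(benzyloxy)-3-methylbutyl]phenyl}-3-hydroxy-5,6-dimethoxy-4H-chromen-4-one
Product: 23 3,7-dihydroxy-2-{4-hydroxy-3-[(3S)-4-hydroxy-3-methylbutyl]phenyl}-5,6-dimethoxy-4H-chromen-4-one
Conditions: H2 (1 atm), Pd(OH)2/C (20 wt %), EtOAc–MeOH (1:1), rt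
Reagents that add atoms: none
Why: Palladium-catalysed hydrogenolysis should cleave the two aryl benzyl ethers and the primary alkyl benzyl ether in one operation, leaving the flavonol, the methyl ethers and the remote (S) centre untouched.

Compound list

1 | 2,3-dimethoxybenzene-1,4-diol | COc1c(O)ccc(O)c1OC | starting material
2 | 4-(benzyloxy)-2,3-dimethoxyphenol | COc1c(O)ccc(OCc2ccccc2)c1OC | intermediate
3 | 4-(benzyloxy)-6-bromo-2,3-dimethoxyphenol | COc1c(O)c(Br)cc(OCc2ccccc2)c1OC | intermediate
4 | [4-(benzyloxy)-6-bromo-2,3-dimethoxyphenoxy]trimethylsilane | COc1c(O[Si](C)(C)C)c(Br)cc(OCc2ccccc2)c1OC | intermediate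
5 | lithium 4-(benzyloxy)-2,3-dimethoxy-6-(trimethylsilyl)phenolate | [Li+].COc1c([O-])c([Si](C)(C)C)cc(OCc2ccccc2)c1OC | intermediate
6 | 4-(benzyloxy)-2,3-dimethoxy-6-(trimethylsilyl)phenyl trifluoromethanesulfonate | COc1c(OS(=O)(=O)C(F)(F)F)c([Si](C)(C)C)cc(OCc2ccccc2)c1OC | intermediate
7 | methyl (2R)-3-hydroxy-2-methylpropanoate | COC(=O)[C@H](C)CO | starting material
8 | methyl (2R)-3-(benzyloxy)-2-methylpropanoate | COC(=O)[C@H](C)COCc1ccccc1 | intermediate
9 | (2R)-3-(benzyloxy)-2-methylpropanal | O=C[C@H](C)COCc1ccccc1 | intermediate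
10 | ({[(2S)-2-methylbut-3-en-1-yl]oxy}methyl)benzene | C=C[C@H](C)COCc1ccccc1 | intermediate
11 | 4-(benzyloxy)-3-bromobenzaldehyde | O=Cc1ccc(OCc2ccccc2)c(Br)c1 | starting material
12 | 9-[(3S)-4-(benzyloxy)-3-methylbutyl]-9-borabicyclo[3.3.1]nonane | B1(CC[C@H](C)COCc2ccccc2)C2CCCC1CCC2 | intermediate
13 | 4-(benzyloxy)-3-[(3S)-4-(benzyloxy)-3-methylbutyl]benzaldehyde | O=Cc1ccc(OCc2ccccc2)c(CC[C@H](C)COCc2ccccc2)c1 | intermediate
14 | 1-(benzyloxy)-2-[(3S)-4-(benzyloxy)-3-methylbutyl]-4-(2,2-dibromoethenyl)benzene | BrC(Br)=Cc1ccc(OCc2ccccc2)c(CC[C@H](C)COCc2ccccc2)c1 | intermediate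
15 | lithium {4-(benzyloxy)-3-[(3S)-4-(benzyloxy)-3-methylbutyl]phenyl}acetylide | [Li]C#Cc1ccc(OCc2ccccc2)c(CC[C@H](C)COCc2ccccc2)c1 | intermediate
16 | 3-{4-(benzyloxy)-3-[(3S)-4-(benzyloxy)-3-methylbutyl]phenyl}prop-2-ynoic acid | OC(=O)C#Cc1ccc(OCc2ccccc2)c(CC[C@H](C)COCc2ccccc2)c1 | intermediate
17 | 5-(benzyloxy)-3,4-dimethoxy-1,2-didehydrobenzene (the aryne; triple bond between the former C–OTf and C–Si carbons) | COC1=C(OC)C(OCc2ccccc2)=CC#C1 | intermediate
18 | 1-[4-(benzyloxy)-6-hydroxy-2,3-dimethoxyphenyl]-3-{4-(benzyloxy)-3-[(3S)-4-(benzyloxy)-3-methylbutyl]phenyl}prop-2-yn-1-one (present as its caesium phenolate) | COc1c(OCc2ccccc2)cc(O)c(C(=O)C#Cc2ccc(OCc3ccccc3)c(CC[C@H](C)COCc3ccccc3)c2)c1OC | intermediate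
19 | 7-(benzyloxy)-2-{4-(benzyloxy)-3-[(3S)-4-(benzyloxy)-3-methylbutyl]phenyl}-5,6-dimethoxy-4H-chromen-4-one | COc1c(OCc2ccccc2)cc2oc(-c3ccc(OCc4ccccc4)c(CC[C@H](C)COCc4ccccc4)c3)cc(=O)c2c1OC | intermediate
20 | 3-lithio derivative of 19 (lithium at C3 of the chromenone) | COc1c(OCc2ccccc2)cc2oc(-c3ccc(OCc4ccccc4)c(CC[C@H](C)COCc4ccccc4)c3)c([Li])c(=O)c2c1OC | intermediate
21 | dimethyl [7-(benzyloxy)-2-{4-(benzyloxy)-3-[(3S)-4-(benzyloxy)-3-methylbutyl]phenyl}-5,6-dimethoxy-4-oxo-4H-chromen-3-yl]boronate | COB(OC)c1c(-c2ccc(OCc3ccccc3)c(CC[C@H](C)COCc3ccccc3)c2)oc2cc(OCc3ccccc3)c(OC)c(OC)c2c1=O | intermediate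
22 | 7-(benzyloxy)-2-{4-(benzyloxy)-3-[(3S)-4-(benzyloxy)-3-methylbutyl]phenyl}-3-hydroxy-5,6-dimethoxy-4H-chromen-4-one | COc1c(OCc2ccccc2)cc2oc(-c3ccc(OCc4ccccc4)c(CC[C@H](C)COCc4ccccc4)c3)c(O)c(=O)c2c1OC | intermediate
23 | 3,7-dihydroxy-2-{4-hydroxy-3-[(3S)-4-hydroxy-3-methylbutyl]phenyl}-5,6-dimethoxy-4H-chromen-4-one | COc1c(O)cc2oc(-c3ccc(O)c(CC[C@H](C)CO)c3)c(O)c(=O)c2c1OC | target

Total step count: 12. Longest linear sequence: 9 steps (steps 4 to 12, from 7 to 23).

Steps most likely to fail

Step 10. The caesium propiolate may lose CO2 at 125 °C, the aryl anion may be protonated before the acyl shift so that only the aryl ester forms, or the phenolate may close 5-exo to the aurone. The fallback uses the aryne only to place the carbon substituent and sets out from 6 and 14. Compound 6 with CsF in moist DMF should give, by insertion of 17 into the C=O bond of DMF in the same orientation and hydrolysis, 4-(benzyloxy)-6-hydroxy-2,3-dimethoxybenzaldehyde F1. Lithium acetylide 15, made from 14 with n-BuLi as in step 9 and used in excess to allow for the phenol, would add to F1 to give the propargylic alcohol 1-[4-(benzyloxy)-6-hydroxy-2,3-dimethoxyphenyl]-3-{4-(benzyloxy)-3-[(3S)-4-(benzyloxy)-3-methylbutyl]phenyl}prop-2-yn-1-ol F2 as a mixture of carbinol epimers. MnO2 in CH2Cl2 would oxidise F2 to ynone 18, and Et2NH in EtOH, which closes such ynones through the enaminone in the 6-endo sense only, would return to the route at 19.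

Step 11. The amide base may add to the pyranone instead of deprotonating C3, metalation may compete at C8 between O1 and the benzyloxy group, or the borate may not form cleanly. The fallback sets out from 19 and changes to electrophilic oxidation of the C2=C3 bond. Dimethyldioxirane in acetone (0 °C → rt) should give the 2,3-epoxide of 19, 7-(benzyloxy)-2-{4-(benzyloxy)-3-[(3S)-4-(benzyloxy)-3-methylbutyl]phenyl}-2,3-epoxy-5,6-dimethoxy-2,3-dihydro-4H-chromen-4-one F3, and catalytic TsOH in CH2Cl2 would isomerise it to 22, where the route is rejoined.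

Step 2. Bromination may occur at C5 beside the benzyloxy group, or the hydroquinone monoether may be oxidised to the quinone with loss of the benzyl group. The fallback sets out from 2 and replaces electrophilic substitution by directed ortho-metalation. Isopropyl isocyanate (Et3N, CH2Cl2) would give 4-(benzyloxy)-2,3-dimethoxyphenyl propan-2-ylcarbamate F4. N-Silylation in the flask (TBSOTf, TMEDA), lithiation with n-BuLi at −78 °C at the only free position ortho to the carbamate, and Me3SiCl would give 4-(benzyloxy)-2,3-dimethoxy-6-(trimethylsilyl)phenyl propan-2-ylcarbamate F5. Et2NH and DBU in MeCN at 40 °C would cleave the carbamate to 4-(benzyloxy)-2,3-dimethoxy-6-(trimethylsilyl)phenol F6, which PhNTf2 in the same flask would convert into 6, so that steps 2 and 3 are both bypassed.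

Further compounds

F1 | step 10 | 4-(benzyloxy)-6-hydroxy-2,3-dimethoxybenzaldehyde | COc1c(OCc2ccccc2)cc(O)c(C=O)c1OC
F2 | step 10 | 1-[4-(benzyloxy)-6-hydroxy-2,3-dimethoxyphenyl]-3-{4-(benzyloxy)-3-[(3S)-4-(benzyloxy)-3-methylbutyl]phenyl}prop-2-yn-1-ol (both epimers at C1) | COc1c(OCc2ccccc2)cc(O)c(C(O)C#Cc2ccc(OCc3ccccc3)c(CC[C@H](C)COCc3ccccc3)c2)c1OC
F3 | step 11 | 7-(benzyloxy)-2-{4-(benzyloxy)-3-[(3S)-4-(benzyloxy)-3-methylbutyl]phenyl}-2,3-epoxy-5,6-dimethoxy-2,3-dihydro-4H-chromen-4-one (both configurations of the epoxide) | COc1c(OCc2ccccc2)cc2OC3(OC3C(=O)c2c1OC)c1ccc(OCc2ccccc2)c(CC[C@H](C)COCc2ccccc2)c1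
F4 | step 2 | 4-(benzyloxy)-2,3-dimethoxyphenyl propan-2-ylcarbamate | CC(C)NC(=O)Oc1ccc(OCc2ccccc2)c(OC)c1OC
F5 | step 2 | 4-(benzyloxy)-2,3-dimethoxy-6-(trimethylsilyl)phenyl propan-2-ylcarbamate | CC(C)NC(=O)Oc1c([Si](C)(C)C)cc(OCc2ccccc2)c(OC)c1OC
F6 | step 2 | 4-(benzyloxy)-2,3-dimethoxy-6-(trimethylsilyl)phenol | COc1c(O)c([Si](C)(C)C)cc(OCc2ccccc2)c1OC
A1 | direct plan | 1-[4-(benzyloxy)-6-hydroxy-2,3-dimethoxyphenyl]ethan-1-one | CC(=O)c1c(O)cc(OCc2ccccc2)c(OC)c1OC
A2 | direct plan | 4-(benzyloxy)-3-[(3S)-4-hydroxy-3-methylbutyl]benzaldehyde | O=Cc1ccc(OCc2ccccc2)c(CC[C@H](C)CO)c1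
A3 | direct plan | (2E)-1-[4-(benzyloxy)-6-hydroxy-2,3-dimethoxyphenyl]-3-{4-(benzyloxy)-3-[(3S)-4-hydroxy-3-methylbutyl]phenyl}prop-2-en-1-one | COc1c(OCc2ccccc2)cc(O)c(C(=O)/C=C/c2ccc(OCc3ccccc3)c(CC[C@H](C)CO)c2)c1OC
A4 | direct plan | 1-(benzyloxy)-4-(dimethoxymethyl)-2-(3-methylbut-3-en-1-yl)benzene | COC(OC)c1ccc(OCc2ccccc2)c(CCC(C)=C)c1
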